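**Retrosynthetic overview**

- Feature: with side-chain locants C1' (CH2 on the quinone) to C25' (CH2 on the cyclohexene), the saturated stretch C4'–C13' carries the methyl stereocentres C7' and C11', three methylenes apart and of like sense. This stretch is C10→C1 of (2E,6E)-farnesol read from tail to head, so both centres are set in one double asymmetric hydrogenation of an achiral C10 diene cut from farnesol, before any alkene that must survive is present.
- Disconnections, last made first: C1'–C2' (E-alkenylalane from a terminal alkyne plus chloromethyl-menadione, zerovalent nickel); C13'–C14' (alkylzinc of the stereodiad plus an E-alkenyl iodide); C24'–C25' (α-cyclogeranyl sulfone anion plus an allylic bromide made from geranyl bromide).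
- Ring stereocentre: CBS reduction of 2-iodo-4,4-dimethylcyclohexenone, then a Wittig–Still [2,3] shift that relays the carbinol chirality to carbon and moves the alkene into the α position.
- Rings: none is formed. The cyclohexene is bought as 4,4-dimethylcyclohex-2-enone and the naphthoquinone as menadione; the chain is joined from the cyclohexene end towards the quinone.

Key step: step 20

Remark: by CIP analysis the target is (S) at the ring carbon, (R) at C7' and (S) at C11', with all four chain alkenes E.
Assumption: in the oxazaborolidine reduction the 2-iodoalkenyl arm is taken as the larger carbonyl substituent, so the (S)-catalyst is expected to give the (R)-carbinol; the catalyst antipode would be used if the carbinol proved to be (S).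

**Ring fragment**

Step 1
Reactants: 1 4,4-dimethylcyclohex-2-en-1-one
Product: 2 2-iodo-4,4-dimethylcyclohex-2-en-1-one
Conditions: I2, pyridine/CH2Cl2 (1:1), 0 °C to rt
Reagents that add atoms: iodine, [I][I]
Why: α-Iodination of the enone by conjugate addition of pyridine, iodination of the enolate and elimination, which installs the handle for the later methylation and makes the alkenyl arm the large group for the reduction.

Step 2
Reactants: 2 2-iodo-4,4-dimethylcyclohex-2-en-1-one
Product: 3 (1R)-2-iodo-4,4-dimethylcyclohex-2-en-1-ol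
Conditions: (S)-Me-CBS oxazaborolidine [(S)-1-methyl-3,3-diphenyltetrahydro-1H,3H-pyrrolo[1,2-c][1,3,2]oxazaborole] (10 mol %), BH3·SMe2, THF, −20 °C; MeOH quench
Reagents that add atoms: none
Why: Corey–Bakshi–Shibata reduction, in which the ketone binds the catalyst boron anti to the larger iodoalkenyl arm and hydride is delivered within the complex to one carbonyl face, which should give the (R)-carbinol that is the source of the ring stereocentre.

Step 3
Reactants: 3 (1R)-2-iodo-4,4-dimethylcyclohex-2-en-1-ol
Product: 4 (1R)-2,4,4-trimethylcyclohex-2-en-1-ol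
Conditions: Me2Zn (3 equiv), Pd(dppf)Cl2 (5 mol %), THF, 0 to 50 °C
Reagents that add atoms: dimethylzinc, C[Zn]C
Why: Negishi cross-coupling of the alkenyl iodide with the methylzinc reagent (the hydroxyl is carried as its zinc alkoxide), which does not touch the carbinol centre.

Step 4
Reactants: 4 (1R)-2,4,4-trimethylcyclohex-2-en-1-ol
Product: 5 tributyl({[(1R)-2,4,4-trimethylcyclohex-2-en-1-yl]oxy}methyl)stannane
Conditions: KH, THF, 0 °C; Bu3SnCH2I, 0 °C to rt
Reagents that add atoms: (iodomethyl)tributylstannane, IC[Sn](CCCC)(CCCC)CCCC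
Why: Williamson etherification of the potassium alkoxide at the unhindered primary iodide, with no bond to the stereocentre broken.

Step 5
Reactants: 5 tributyl({[(1R)-2,4,4-trimethylcyclohex-2-en-1-yl]oxy}methyl)stannane
Product: 7 (S)-alpha-cyclogeraniol [(1S)-2,6,6-trimethylcyclohex-2-en-1-yl]methanol, via lithiomethyl ether 6 (not isolated)
Conditions: n-BuLi, THF, −78 °C, then slowly to −20 °C; H2O quench
Reagents that add atoms: none
Why: Wittig–Still [2,3]-sigmatropic rearrangement, in which tin–lithium exchange gives the unstabilised alkoxymethyllithium that bonds suprafacially to the far alkene carbon on the face the oxygen leaves, so the (R)-carbinol becomes the (S)-ring stereocentre and the alkene moves to the α position.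

Step 6
Reactants: 7 (S)-alpha-cyclogeraniol
Product: 8 phenyl {[(1S)-2,6,6-trimethylcyclohex-2-en-1-yl]methyl} sulfide
Conditions: PhSSPh, n-Bu3P, pyridine, rt to 60 °C
Reagents that add atoms: diphenyl disulfide, c1ccccc1SSc1ccccc1
Why: Hata-type substitution, in which the alkoxyphosphonium ion is displaced by thiolate at the primary carbon (SN2), leaving the neighbouring stereocentre untouched.

Step 7
Reactants: 8 phenyl {[(1S)-2,6,6-trimethylcyclohex-2-en-1-yl]methyl} sulfide
Product: 9 (S)-alpha-cyclogeranyl phenyl sulfone, ({[(1S)-2,6,6-trimethylcyclohex-2-en-1-yl]methyl}sulfonyl)benzene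
Conditions: (NH4)6Mo7O24·4H2O (10 mol %), 30% H2O2, EtOH, 0 °C to rt
Reagents that add atoms: hydrogen peroxide, OO
Why: Molybdate-catalysed peroxide oxidation of sulfide to sulfone, which is much faster than epoxidation of the trisubstituted ring alkene.

**Geranyl-derived chain**

Step 8
Reactants: 10 geranyl bromide; 11 1-(trimethylsilyl)propyne
Product: 13 trimethyl[(5E)-6,10-dimethylundeca-5,9-dien-1-yn-1-yl]silane, via lithiated silylpropyne 12 (not isolated)
Conditions: 11, n-BuLi, THF, −78 to −20 °C; then 10, −78 °C to rt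
Reagents that add atoms: none
Why: Propargylic lithiation of the silylpropyne and SN2 alkylation by the primary allylic bromide, the silyl group steering reaction to the propargyl terminus and the E alkene of the geranyl unit being retained.

Step 9
Reactants: 13 trimethyl[(5E)-6,10-dimethylundeca-5,9-dien-1-yn-1-yl]silane
Product: 14 (2E,6E)-2,6-dimethyl-11-(trimethylsilyl)undeca-2,6-dien-10-yn-1-ol
Conditions: SeO2 (0.3 equiv), salicylic acid (0.1 equiv), t-BuOOH (70% in water, 3 equiv), CH2Cl2, rt; then NaBH4, MeOH, 0 °C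
Reagents that add atoms: tert-butyl hydroperoxide, CC(C)(C)OO (oxygen passed on through selenium dioxide, O=[Se]=O)
Why: SeO2/t-BuOOH allylic oxidation (ene reaction then [2,3] shift), which is selective for the E-methyl of the terminal, most electron-rich alkene, the borohydride returning any over-oxidised enal to the allylic alcohol.

Step 10
Reactants: 14 (2E,6E)-2,6-dimethyl-11-(trimethylsilyl)undeca-2,6-dien-10-yn-1-ol
Product: 15 [(5E,9E)-11-bromo-6,10-dimethylundeca-5,9-dien-1-yn-1-yl]trimethylsilane
Conditions: CBr4, PPh3, CH2Cl2, 0 °C; used without chromatography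
Reagents that add atoms: carbon tetrabromide, BrC(Br)(Br)Br
Why: Appel bromination, an SN2 displacement of the oxyphosphonium at the primary allylic carbon that should proceed without allylic transposition or loss of E geometry at 0 °C.

**Union of ring and chain, tail alkenyl iodide**

Step 11
Reactants: 9 (S)-alpha-cyclogeranyl phenyl sulfone; 15 [(5E,9E)-11-bromo-6,10-dimethylundeca-5,9-dien-1-yn-1-yl]trimethylsilane
Product: 17 trimethyl{(5E,9E)-6,10-dimethyl-12-(phenylsulfonyl)-12-[(1S)-2,6,6-trimethylcyclohex-2-en-1-yl]dodeca-5,9-dien-1-yn-1-yl}silane (both epimers at C12), via lithiated sulfone 16 (not isolated)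
Conditions: 9, n-BuLi, THF, −78 °C; then 15, THF/DMPU, −78 to −20 °C
Reagents that add atoms: none
Why: Alkylation of the α-sulfonyl carbanion by the allylic bromide forms the C24'–C25' bond; the ring stereocentre is not deprotonated and the new sulfone-bearing centre is removed in the next step.

Step 12
Reactants: 17 the ring–chain sulfone
Product: 18 trimethyl{(5E,9E)-6,10-dimethyl-12-[(1S)-2,6,6-trimethylcyclohex-2-en-1-yl]dodeca-5,9-dien-1-yn-1-yl}silane
Conditions: 6% Na(Hg), Na2HPO4, MeOH/THF, −20 °C
Reagents that add atoms: none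
Why: Reductive desulfonylation by electron transfer from the amalgam, the phosphate buffer suppressing base-induced alkene migration, and any partial loss of the alkynyl silyl group being harmless since it is removed next.

Step 13
Reactants: 18 the silyl dienyne
Product: 19 (5E,9E)-6,10-dimethyl-12-[(1S)-2,6,6-trimethylcyclohex-2-en-1-yl]dodeca-5,9-dien-1-yne
Conditions: K2CO3, MeOH/THF, rt
Reagents that add atoms: none
Why: Methoxide-induced protodesilylation of the alkynylsilane, which leaves the alkenes untouched.

Step 14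
Reactants: 19 (5E,9E)-6,10-dimethyl-12-[(1S)-2,6,6-trimethylcyclohex-2-en-1-yl]dodeca-5,9-dien-1-yne
Product: 21 (1E,5E,9E)-1-iodo-2,6,10-trimethyl-12-[(1S)-2,6,6-trimethylcyclohex-2-en-1-yl]dodeca-1,5,9-triene, via E-alkenyldimethylalane 20 (not isolated)
Conditions: Me3Al (2.5 equiv), Cp2ZrCl2 (0.5 equiv), CH2Cl2, 0 °C to rt; then I2, THF, −30 to 0 °C
Reagents that add atoms: trimethylaluminium, C[Al](C)C; iodine, [I][I]
Why: Zirconium-catalysed methylalumination (Negishi carboalumination) adds methyl and aluminium syn across the terminal alkyne with methyl on the inner carbon, and iodinolysis with retention gives the E-alkenyl iodide, the trisubstituted alkenes being inert.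

**Farnesol-derived stereodiad**

Step 15
Reactants: 22 (2E,6E)-farnesol
Product: 23 (2E,6E)-farnesyl pivalate
Conditions: PivCl, pyridine, 4-(dimethylamino)pyridine (cat.), CH2Cl2, 0 °C to rt
Reagents that add atoms: pivaloyl chloride, CC(C)(C)C(Cl)=O
Why: Acylation of the primary allylic alcohol, giving an ester that deactivates the 2,3-alkene towards electrophiles and later keeps the two chain termini distinct.

Step 16
Reactants: 23 (2E,6E)-farnesyl pivalate
Product: 24 (2E,6E)-10-bromo-11-hydroxy-3,7,11-trimethyldodeca-2,6-dien-1-yl pivalate (racemic at C10)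
Conditions: NBS (1.1 equiv), THF/H2O, 0 °C
Reagents that add atoms: N-bromosuccinimide, O=C1CCC(=O)N1Br; water, O
Why: Terminal-selective bromohydrin formation, in which the bromonium ion forms on the most exposed, electron-rich terminal alkene and water opens it at the tertiary carbon.

Step 17
Reactants: 24 the bromohydrin
Product: 25 (2E,6E)-10,11-epoxy-3,7,11-trimethyldodeca-2,6-dien-1-yl pivalate (racemic)
Conditions: K2CO3, MeOH, 0 °C to rt, short reaction time
Reagents that add atoms: none
Why: Intramolecular Williamson closure of the bromohydrin to the epoxide, under conditions mild enough to leave the hindered pivalate intact.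

Step 18
Reactants: 25 the 10,11-epoxide
Product: 26 (2E,6E)-3,7-dimethyl-10-oxodeca-2,6-dien-1-yl pivalate
Conditions: H5IO6, THF/Et2O, 0 °C
Reagents that add atoms: none
Why: Periodic acid opens the epoxide to the glycol and cleaves it (Malaprade cleavage), removing the three terminal carbons as acetone without touching the trisubstituted alkenes.

Step 19
Reactants: 26 (2E,6E)-3,7-dimethyl-10-oxodeca-2,6-dien-1-yl pivalate
Product: 27 (2E,6E)-10-hydroxy-3,7-dimethyldeca-2,6-dien-1-yl pivalate
Conditions: NaBH4, MeOH, 0 °C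
Reagents that add atoms: none
Why: Borohydride reduction of the aldehyde, chemoselective over the ester and the alkenes, gives the achiral diene substrate with two different termini.

Step 20
Reactants: 27 (2E,6E)-10-hydroxy-3,7-dimethyldeca-2,6-dien-1-yl pivalate
Product: 28 (3S,7R)-10-hydroxy-3,7-dimethyldecyl pivalate
Conditions: H2 (50 bar), [Ir(cod)(L*)][B(C6H3-3,5-(CF3)2)4] (1 mol %), L* = single enantiomer of 7-(di-o-tolylphosphinooxy)-2-phenyl-6,7-dihydro-5H-cyclopenta[b]pyridine (the antipode that takes (2E,6E)-farnesol to the (3S,7S)-hexahydro alcohol), CH2Cl2, rt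
Reagents that add atoms: none
Why: After hydrogenative loss of cyclooctadiene, the cationic iridium dihydride binds one alkene of 27, and migratory insertion followed by C–H reductive elimination (a trivalent/pentavalent iridium cycle) places two hydrogens syn on one face; the catalyst then repeats this at the second alkene, so four C–H bonds and both stereocentres (C3 and C7 of 28, later C11' and C7') form in one operation. The closest known reaction type is the iridium pyridine–phosphinite hydrogenation of (2E,6E)-farnesol and of tocotrienyl esters, in which several purely alkyl-substituted C=C bonds are reduced independently under catalyst control. No ring is closed in this step. Each new stereocentre is fixed by the ligand pocket, which places the lone vinylic hydrogen of the bound alkene in its most crowded quadrant; both alkenes are E and point the same way along the chain, so one ligand enantiomer gives both methyl centres the same spatial sense, (3S,7R) in 28, the descriptors differing only because the oxygen-bearing terminus outranks the chain at each end. The step needs high enantioface selectivity at two alkenes independently and no E/Z leakage, which is secured by the geometric purity of the bought farnesol, by the non-coordinating solvent and counterion, and by a substrate that holds only the two alkenes to be reduced, the hydroxyl and the pivalate binding only weakly. The cyclohexene alkene and the four E chain alkenes of the target, which would not survive these conditions, enter only after this step.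

Step 21
Reactants: 28 (3S,7R)-10-hydroxy-3,7-dimethyldecyl pivalate
Product: 29 (3S,7R)-10-iodo-3,7-dimethyldecyl pivalate
Conditions: I2, PPh3, imidazole, CH2Cl2, 0 °C to rt
Reagents that add atoms: iodine, [I][I]
Why: Appel-type iodination of the primary alcohol through the oxyphosphonium ion, remote from both stereocentres.

Step 22
Reactants: 29 (3S,7R)-10-iodo-3,7-dimethyldecyl pivalate; 30 ethynyltrimethylsilane
Product: 32 (3S,7R)-3,7-dimethyl-12-(trimethylsilyl)dodec-11-yn-1-yl pivalate, via lithium silylacetylide 31 (not isolated)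
Conditions: 30, n-BuLi, THF, −78 °C; then 29, DMPU, −20 °C to rt
Reagents that add atoms: none
Why: SN2 alkylation of the lithium acetylide by the primary iodide, accelerated by the dipolar cosolvent, with the hindered pivalate carbonyl expected to resist addition at these temperatures.

Step 23
Reactants: 32 (3S,7R)-3,7-dimethyl-12-(trimethylsilyl)dodec-11-yn-1-yl pivalate
Product: 33 (3S,7R)-3,7-dimethyl-12-(trimethylsilyl)dodec-11-yn-1-ol
Conditions: i-Bu2AlH (2.2 equiv), CH2Cl2, −78 °C; aqueous KNaC4H4O6 work-up
Reagents that add atoms: none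
Why: Reductive cleavage of the pivalate by the aluminium hydride at −78 °C, where hydroalumination of the silylalkyne does not compete.

Step 24
Reactants: 33 (3S,7R)-3,7-dimethyl-12-(trimethylsilyl)dodec-11-yn-1-ol
Product: 34 [(6R,10S)-12-iodo-6,10-dimethyldodec-1-yn-1-yl]trimethylsilane
Conditions: I2, PPh3, imidazole, CH2Cl2, 0 °C to rt
Reagents that add atoms: iodine, [I][I]
Why: Appel-type iodination of the second primary alcohol gives the precursor of the alkylmetal, with both stereocentres untouched.

**Chain completion**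

Step 25
Reactants: 34 [(6R,10S)-12-iodo-6,10-dimethyldodec-1-yn-1-yl]trimethylsilane; 21 (1E,5E,9E)-1-iodo-2,6,10-trimethyl-12-[(1S)-2,6,6-trimethylcyclohex-2-en-1-yl]dodeca-1,5,9-triene
Product: 37 trimethyl{(6R,10S,13E,17E,21E)-6,10,14,18,22-pentamethyl-24-[(1S)-2,6,6-trimethylcyclohex-2-en-1-yl]tetracosa-13,17,21-trien-1-yn-1-yl}silane, via alkyllithium 35 (not isolated), via alkylzinc bromide 36 (not isolated)
Conditions: 34, t-BuLi (2.1 equiv), Et2O, −78 °C; ZnBr2, THF, −78 to 0 °C; then 21, Pd(dppf)Cl2 (5 mol %), THF, rt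
Reagents that add atoms: none
Why: Negishi sp3–sp2 coupling, in which iodine–lithium exchange and transmetalation give a primary alkylzinc that couples with the alkenyl iodide on zerovalent palladium (formed from the precatalyst by the organozinc) with retention of E geometry, forming C13'–C14' without touching the silylalkyne.

Step 26
Reactants: 37 the full side chain as silylalkyne
Product: 38 (6R,10S,13E,17E,21E)-6,10,14,18,22-pentamethyl-24-[(1S)-2,6,6-trimethylcyclohex-2-en-1-yl]tetracosa-13,17,21-trien-1-yne
Conditions: K2CO3, MeOH/THF, rt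
Reagents that add atoms: none
Why: Methoxide-induced protodesilylation frees the terminal alkyne for the last carbometalation.

**Quinone and final coupling**

Step 27
Reactants: 39 menadione (2-methyl-1,4-naphthoquinone)
Product: 40 2-(chloromethyl)-3-methyl-1,4-naphthoquinone
Conditions: aqueous HCHO (37%), HCl (gas), AcOH, rt
Reagents that add atoms: formaldehyde, C=O; hydrogen chloride, Cl
Why: Blanc-type chloromethylation at the only unsubstituted quinone carbon gives the allylic-type chloride used as the electrophile.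

Step 28
Reactants: 38 the full side chain as terminal alkyne; 40 2-(chloromethyl)-3-methyl-1,4-naphthoquinone
Product: 42 target CNP0165638.1, via E-alkenyldimethylalane 41 (not isolated)
Conditions: 38, Me3Al (2 equiv), Cp2ZrCl2 (0.25 equiv), ClCH2CH2Cl, 0 °C to rt; volatiles and excess Me3Al removed in vacuo, hexane trituration; then 40, NiCl2(PPh3)2 (5 mol %) pre-reduced with n-BuLi (10 mol %) to zerovalent nickel, THF, −20 °C to rt
Reagents that add atoms: trimethylaluminium, C[Al](C)C
Why: Syn methylalumination sets the E C2'=C3' alkene, and the nickel-catalysed coupling of the alkenylalane with the chloromethylquinone (oxidative addition of C–Cl, transmetalation from aluminium, reductive elimination with retention) forms C1'–C2', removal of free Me3Al beforehand protecting the quinone carbonyls.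

**Compound list**

1 | 4,4-dimethylcyclohex-2-en-1-one | CC1(C)CCC(=O)C=C1 | starting material
2 | 2-iodo-4,4-dimethylcyclohex-2-en-1-one | CC1(C)CCC(=O)C(I)=C1 | intermediate
3 | (1R)-2-iodo-4,4-dimethylcyclohex-2-en-1-ol | O[C@@H]1CCC(C)(C)C=C1I | intermediate
4 | (1R)-2,4,4-trimethylcyclohex-2-en-1-ol | O[C@@H]1CCC(C)(C)C=C1C | intermediate
5 | tributyl({[(1R)-2,4,4-trimethylcyclohex-2-en-1-yl]oxy}methyl)stannane | CCCC[Sn](CCCC)(CCCC)CO[C@@H]1CCC(C)(C)C=C1C | intermediate
6 | lithiomethyl ether of 4 | [Li]CO[C@@H]1CCC(C)(C)C=C1C | intermediate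
7 | (S)-alpha-cyclogeraniol, [(1S)-2,6,6-trimethylcyclohex-2-en-1-yl]methanol | CC1=CCCC(C)(C)[C@@H]1CO | intermediate
8 | phenyl {[(1S)-2,6,6-trimethylcyclohex-2-en-1-yl]methyl} sulfide | CC1=CCCC(C)(C)[C@@H]1CSc1ccccc1 | intermediate
9 | (S)-alpha-cyclogeranyl phenyl sulfone | CC1=CCCC(C)(C)[C@@H]1CS(=O)(=O)c1ccccc1 | intermediate
10 | geranyl bromide | CC(C)=CCC/C(C)=C/CBr | starting material
11 | 1-(trimethylsilyl)propyne | CC#C[Si](C)(C)C | starting material
12 | 3-lithio-1-(trimethylsilyl)propyne | [Li]CC#C[Si](C)(C)C | intermediate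
13 | trimethyl[(5E)-6,10-dimethylundeca-5,9-dien-1-yn-1-yl]silane | CC(C)=CCC/C(C)=C/CCC#C[Si](C)(C)C | intermediate
14 | (2E,6E)-2,6-dimethyl-11-(trimethylsilyl)undeca-2,6-dien-10-yn-1-ol | OC/C(C)=C/CC/C(C)=C/CCC#C[Si](C)(C)C | intermediate
15 | [(5E,9E)-11-bromo-6,10-dimethylundeca-5,9-dien-1-yn-1-yl]trimethylsilane | BrC/C(C)=C/CC/C(C)=C/CCC#C[Si](C)(C)C | intermediate
16 | lithiated sulfone 9 | CC1=CCCC(C)(C)[C@@H]1C([Li])S(=O)(=O)c1ccccc1 | intermediate
17 | ring–chain sulfone (both epimers at the sulfone carbon) | CC1=CCCC(C)(C)[C@@H]1C(C/C(C)=C/CC/C(C)=C/CCC#C[Si](C)(C)C)S(=O)(=O)c1ccccc1 | intermediate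
18 | trimethyl{(5E,9E)-6,10-dimethyl-12-[(1S)-2,6,6-trimethylcyclohex-2-en-1-yl]dodeca-5,9-dien-1-yn-1-yl}silane | CC1=CCCC(C)(C)[C@@H]1CC/C(C)=C/CC/C(C)=C/CCC#C[Si](C)(C)C | intermediate
19 | (5E,9E)-6,10-dimethyl-12-[(1S)-2,6,6-trimethylcyclohex-2-en-1-yl]dodeca-5,9-dien-1-yne | CC1=CCCC(C)(C)[C@@H]1CC/C(C)=C/CC/C(C)=C/CCC#C | intermediate
20 | dimethyl{(1E,5E,9E)-2,6,10-trimethyl-12-[(1S)-2,6,6-trimethylcyclohex-2-en-1-yl]dodeca-1,5,9-trien-1-yl}alane | CC1=CCCC(C)(C)[C@@H]1CC/C(C)=C/CC/C(C)=C/CC/C(C)=C/[Al](C)C | intermediate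
21 | (1E,5E,9E)-1-iodo-2,6,10-trimethyl-12-[(1S)-2,6,6-trimethylcyclohex-2-en-1-yl]dodeca-1,5,9-triene | CC1=CCCC(C)(C)[C@@H]1CC/C(C)=C/CC/C(C)=C/CC/C(C)=C/I | intermediate
22 | (2E,6E)-farnesol | CC(C)=CCC/C(C)=C/CC/C(C)=C/CO | starting material
23 | (2E,6E)-farnesyl pivalate | CC(C)=CCC/C(C)=C/CC/C(C)=C/COC(=O)C(C)(C)C | intermediate
24 | (2E,6E)-10-bromo-11-hydroxy-3,7,11-trimethyldodeca-2,6-dien-1-yl pivalate (racemic at C10) | CC(C)(O)C(Br)CC/C(C)=C/CC/C(C)=C/COC(=O)C(C)(C)C | intermediate
25 | (2E,6E)-10,11-epoxy-3,7,11-trimethyldodeca-2,6-dien-1-yl pivalate (racemic) | CC1(C)OC1CC/C(C)=C/CC/C(C)=C/COC(=O)C(C)(C)C | intermediate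
26 | (2E,6E)-3,7-dimethyl-10-oxodeca-2,6-dien-1-yl pivalate | O=CCC/C(C)=C/CC/C(C)=C/COC(=O)C(C)(C)C | intermediate
27 | (2E,6E)-10-hydroxy-3,7-dimethyldeca-2,6-dien-1-yl pivalate | OCCC/C(C)=C/CC/C(C)=C/COC(=O)C(C)(C)C | intermediate
28 | (3S,7R)-10-hydroxy-3,7-dimethyldecyl pivalate | CC(C)(C)C(=O)OCC[C@@H](C)CCC[C@@H](C)CCCO | intermediate
29 | (3S,7R)-10-iodo-3,7-dimethyldecyl pivalate | CC(C)(C)C(=O)OCC[C@@H](C)CCC[C@@H](C)CCCI | intermediate
30 | ethynyltrimethylsilane | C#C[Si](C)(C)C | starting material
31 | lithium (trimethylsilyl)acetylide | [Li]C#C[Si](C)(C)C | intermediate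
32 | (3S,7R)-3,7-dimethyl-12-(trimethylsilyl)dodec-11-yn-1-yl pivalate | CC(C)(C)C(=O)OCC[C@@H](C)CCC[C@@H](C)CCCC#C[Si](C)(C)C | intermediate
33 | (3S,7R)-3,7-dimethyl-12-(trimethylsilyl)dodec-11-yn-1-ol | OCC[C@@H](C)CCC[C@@H](C)CCCC#C[Si](C)(C)C | intermediate
34 | [(6R,10S)-12-iodo-6,10-dimethyldodec-1-yn-1-yl]trimethylsilane | ICC[C@@H](C)CCC[C@@H](C)CCCC#C[Si](C)(C)C | intermediate
35 | [(3R,7R)-3,7-dimethyl-12-(trimethylsilyl)dodec-11-yn-1-yl]lithium | [Li]CC[C@@H](C)CCC[C@@H](C)CCCC#C[Si](C)(C)C | intermediate
36 | [(3S,7R)-3,7-dimethyl-12-(trimethylsilyl)dodec-11-yn-1-yl]zinc bromide | Br[Zn]CC[C@@H](C)CCC[C@@H](C)CCCC#C[Si](C)(C)C | intermediate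
37 | trimethyl{(6R,10S,13E,17E,21E)-6,10,14,18,22-pentamethyl-24-[(1S)-2,6,6-trimethylcyclohex-2-en-1-yl]tetracosa-13,17,21-trien-1-yn-1-yl}silane | CC1=CCCC(C)(C)[C@@H]1CC/C(C)=C/CC/C(C)=C/CC/C(C)=C/CC[C@@H](C)CCC[C@@H](C)CCCC#C[Si](C)(C)C | intermediate
38 | (6R,10S,13E,17E,21E)-6,10,14,18,22-pentamethyl-24-[(1S)-2,6,6-trimethylcyclohex-2-en-1-yl]tetracosa-13,17,21-trien-1-yne | CC1=CCCC(C)(C)[C@@H]1CC/C(C)=C/CC/C(C)=C/CC/C(C)=C/CC[C@@H](C)CCC[C@@H](C)CCCC#C | intermediate
39 | menadione (2-methyl-1,4-naphthoquinone) | CC1=CC(=O)c2ccccc2C1=O | starting material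
40 | 2-(chloromethyl)-3-methyl-1,4-naphthoquinone | CC1=C(CCl)C(=O)c2ccccc2C1=O | intermediate
41 | dimethyl{(1E,6R,10S,13E,17E,21E)-2,6,10,14,18,22-hexamethyl-24-[(1S)-2,6,6-trimethylcyclohex-2-en-1-yl]tetracosa-1,13,17,21-tetraen-1-yl}alane | CC1=CCCC(C)(C)[C@@H]1CC/C(C)=C/CC/C(C)=C/CC/C(C)=C/CC[C@@H](C)CCC[C@@H](C)CCC/C(C)=C/[Al](C)C | intermediate
42 | CNP0165638.1, 2-methyl-3-{(2E,7R,11S,14E,18E,22E)-3,7,11,15,19,23-hexamethyl-25-[(1S)-2,6,6-trimethylcyclohex-2-en-1-yl]pentacosa-2,14,18,22-tetraen-1-yl}naphthalene-1,4-dione | CC1=CCCC(C)(C)[C@@H]1CC/C(C)=C/CC/C(C)=C/CC/C(C)=C/CC[C@@H](C)CCC[C@@H](C)CCC/C(C)=C/CC1=C(C)C(=O)c2ccccc2C1=O | target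

**Step count**

Total steps: 28. Longest linear sequence: 14 steps (from 1 through steps 1–7, 11–14, 25, 26 and 28 to 42).

**Three steps most likely to fail**

1. Step 5 (Wittig–Still shift). The lithiomethyl ether may take the [1,2] radical-pair path, or be quenched before it can bond to the alkene carbon flanked by the quaternary centre, so the carbinol chirality would not be relayed cleanly.
Fallback, setting out from 4 and coming back at 7: alcohol 4 would be heated with triethyl orthoacetate and a trace of propionic acid at 140 °C (Johnson–Claisen). The chair [3,3] shift delivers a two-carbon arm to the same carbon and the same face and should give ethyl 2-[(1S)-2,6,6-trimethylcyclohex-2-en-1-yl]acetate F1. Its potassium enolate (KN(SiMe3)2, THF, −78 °C) would be hydroxylated with 2-(phenylsulfonyl)-3-phenyloxaziridine to ethyl 2-hydroxy-2-[(1S)-2,6,6-trimethylcyclohex-2-en-1-yl]acetate F2 (either epimer at the new carbinol). LiAlH4 in THF would give 1-[(1S)-2,6,6-trimethylcyclohex-2-en-1-yl]ethane-1,2-diol F3. NaIO4 in buffered aqueous THF at 0 °C would remove the extra carbon to give (S)-alpha-cyclocitral F4, which would be extracted cold and reduced at once with NaBH4 to 7, so that this epimerisable aldehyde is not stored.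

2. Step 28 (one-pot methylalumination and nickel coupling with the free quinone). Methyl transfer from residual aluminium species or electron transfer to the unprotected quinone may outrun the cross-coupling, and late material would be lost.
Fallback, setting out from 39 (with alane 41 made from 38 as in step 28) and coming back at 42: menadione 39 would be reduced with Na2S2O4 in EtOAc/water to 2-methylnaphthalene-1,4-diol F5 and methylated (Me2SO4, KOH, acetone) to 1,4-dimethoxy-2-methylnaphthalene F6. Chloromethylation (paraformaldehyde, HCl, AcOH) would give 2-(chloromethyl)-1,4-dimethoxy-3-methylnaphthalene F7. Alane 41 would be coupled with this benzylic chloride under the same zerovalent nickel catalyst (NiCl2(PPh3)2 reduced with n-BuLi) to the hydroquinone dimethyl ether of the target F8. (NH4)2Ce(NO3)6 in MeCN/water at 0 °C would then unmask quinone 42.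

3. Step 20 (double asymmetric hydrogenation). Incomplete enantioface discrimination at one of the two alkenes, or alkene isomerisation before reduction, would give diastereomers that cannot be removed later.
Fallback, setting out from 11 (as its lithio derivative 12) and coming back at 28: one centre would be taken from the chiral pool and the other set by a hydroxyl-directed hydrogenation.
- 12 would be alkylated with bought (S)-citronellyl bromide F9 (THF/DMPU) to trimethyl[(6R)-6,10-dimethylundec-9-en-1-yn-1-yl]silane F10.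
- K2CO3 in MeOH would give (6R)-6,10-dimethylundec-9-en-1-yne F11.
- Methylalumination (Me3Al, Cp2ZrCl2) would give the E-alkenyldimethylalane F12, which as its ate complex (n-BuLi) would be trapped with paraformaldehyde to (2E,7R)-3,7,11-trimethyldodeca-2,10-dien-1-ol F13.
- Ru–BINAP hydrogenation of this allylic alcohol (Ru(OAc)2[(R)-BINAP], H2, MeOH; the ligand antipode that takes geraniol to (S)-citronellol) reduces only the 2,3-alkene and should give (3S,7R)-3,7,11-trimethyldodec-10-en-1-ol F14.
- Pivaloylation would give (3S,7R)-3,7,11-trimethyldodec-10-en-1-yl pivalate F15.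
- Ozonolysis in CH2Cl2/MeOH at −78 °C with NaBH4 work-up would give 28.

**Further compounds**

F1 | step 5 | ethyl 2-[(1S)-2,6,6-trimethylcyclohex-2-en-1-yl]acetate | CC1=CCCC(C)(C)[C@@H]1CC(=O)OCC
F2 | step 5 | ethyl 2-hydroxy-2-[(1S)-2,6,6-trimethylcyclohex-2-en-1-yl]acetate (either epimer at the carbinol) | CC1=CCCC(C)(C)[C@@H]1C(O)C(=O)OCC
F3 | step 5 | 1-[(1S)-2,6,6-trimethylcyclohex-2-en-1-yl]ethane-1,2-diol | CC1=CCCC(C)(C)[C@@H]1C(O)CO
F4 | step 5 | (S)-alpha-cyclocitral, (1S)-2,6,6-trimethylcyclohex-2-ene-1-carbaldehyde | CC1=CCCC(C)(C)[C@@H]1C=O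
F5 | step 28 | 2-methylnaphthalene-1,4-diol | Cc1cc(O)c2ccccc2c1O
F6 | step 28 | 1,4-dimethoxy-2-methylnaphthalene | COc1cc(C)c(OC)c2ccccc12
F7 | step 28 | 2-(chloromethyl)-1,4-dimethoxy-3-methylnaphthalene | COc1c(C)c(CCl)c(OC)c2ccccc12
F8 | step 28 | hydroquinone dimethyl ether of the target | CC1=CCCC(C)(C)[C@@H]1CC/C(C)=C/CC/C(C)=C/CC/C(C)=C/CC[C@@H](C)CCC[C@@H](C)CCC/C(C)=C/Cc1c(C)c(OC)c2ccccc2c1OC
F9 | step 20 | (S)-citronellyl bromide (bought) | BrCC[C@@H](C)CCC=C(C)C
F10 | step 20 | trimethyl[(6R)-6,10-dimethylundec-9-en-1-yn-1-yl]silane | C[Si](C)(C)C#CCCC[C@@H](C)CCC=C(C)C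
F11 | step 20 | (6R)-6,10-dimethylundec-9-en-1-yne | C#CCCC[C@@H](C)CCC=C(C)C
F12 | step 20 | dimethyl[(1E,6R)-2,6,10-trimethylundeca-1,9-dien-1-yl]alane | C[Al](C)/C=C(C)/CCC[C@@H](C)CCC=C(C)C
F13 | step 20 | (2E,7R)-3,7,11-trimethyldodeca-2,10-dien-1-ol | OC/C=C(C)/CCC[C@@H](C)CCC=C(C)C
F14 | step 20 | (3S,7R)-3,7,11-trimethyldodec-10-en-1-ol | OCC[C@@H](C)CCC[C@@H](C)CCC=C(C)C
F15 | step 20 | (3S,7R)-3,7,11-trimethyldodec-10-en-1-yl pivalate | CC(C)(C)C(=O)OCC[C@@H](C)CCC[C@@H](C)CCC=C(C)C
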